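The side chain is disconnected between C3' and C4'. The C4' methyl stereocentre, isolated between CH2 groups, is read as a former secondary carbinol carbon, and C3' as the carbanionic end of a three-carbon arm on C2 of the dihydropyran ring B of the chroman. In one operation a copper-catalysed SN2 coupling joins the primary Grignard reagent of the complete (2R)-chroman (rings A and B, from (R)-linalool) to the (2S)-tosylate of the C13 tail (from (S)-propylene oxide and (R)-citronellyl bromide) and sets C4' as R by inversion. A final hydrogenation removes the benzyl group and the terminal alkene.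

Key step: step 9

Assumption: (R)-(−)-linalool, (R)-(−)-citronellyl bromide and (S)-propylene oxide are taken as commercial materials of high enantiomeric purity; their optical purity limits that of C2, C8' and C4'.
Note on descriptors: the descriptor at chroman C2 reads S in 8, 9, 10 and 16, and that of the tail methyl carbon reads S in 14, 15 and 17, only because CIP priorities change; no bond to these centres is broken anywhere.

Step 1
Reactants: 1 3-bromo-5-methylphenol
Product: 2 1-(benzyloxy)-3-bromo-5-methylbenzene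
Conditions: BnBr (1.1 equiv), K2CO3 (1.5 equiv), DMF, rt
Reagents that add atoms: benzyl bromide, BrCc1ccccc1
Why: Williamson ether synthesis on the phenoxide masks the future C6 hydroxyl as a benzyl ether that tolerates the organometallic steps and is removed in the final hydrogenation.

Step 2
Reactants: 2 1-(benzyloxy)-3-bromo-5-methylbenzene
Product: 3 5-(benzyloxy)-1,2-dibromo-3-methylbenzene
Conditions: NBS (1.05 equiv), MeCN, 0 °C to rt, dark
Reagents that add atoms: N-bromosuccinimide, O=C1CCC(=O)N1Br
Why: Electrophilic aromatic bromination with NBS in acetonitrile is directed para to the benzyloxy group, to the position between Br and CH3, which installs the bromine that later becomes the C8a–O bond.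

Step 3
Reactants: 4 (R)-(−)-linalool (1.15 equiv); 3 5-(benzyloxy)-1,2-dibromo-3-methylbenzene
Product: 6 (3R)-1-[5-(benzyloxy)-2-bromo-3-methylphenyl]-3,7-dimethyloct-6-en-3-ol, via B-alkyl-9-BBN borane 5 (not isolated)
Conditions: 9-BBN (1.3 equiv), THF, 0 °C to rt; then 3, PdCl2(dppf) (4 mol%), 3 M aq. NaOH, THF, 60 °C
Reagents that add atoms: none
Why: 9-BBN hydroborates only the monosubstituted vinyl group of 4 in the anti-Markovnikov sense (the trisubstituted alkene and the hindered tertiary OH react far more slowly), and the B-alkyl Suzuki–Miyaura coupling takes place at the C1–Br bond of 3, which has a single ortho substituent and is meta to the benzyloxy group, while the C2–Br bond flanked by Br and CH3 and para to the donor stays; the carbinol stereocentre is not touched.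

Step 4
Reactants: 6 (3R)-1-[5-(benzyloxy)-2-bromo-3-methylphenyl]-3,7-dimethyloct-6-en-3-ol
Product: 7 (2R)-6-(benzyloxy)-2,8-dimethyl-2-(4-methylpent-3-en-1-yl)-3,4-dihydro-2H-chromene
Conditions: Pd(OAc)2 (5 mol%), rac-2-(di-tert-butylphosphino)-1,1'-binaphthyl (6 mol%), Cs2CO3 (1.5 equiv), toluene, 80 °C
Reagents that add atoms: none
Why: Palladium-catalysed intramolecular aryl etherification (Buchwald–Hartwig-type C–O coupling) closes the six-membered ring B by C–O reductive elimination from an aryl palladium alkoxide that has no hydrogen on the carbinol carbon to lose, and because the C2–O bond is never broken the linalool configuration becomes (2R) of the chroman.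

Step 5
Reactants: 7 (2R)-6-(benzyloxy)-2,8-dimethyl-2-(4-methylpent-3-en-1-yl)-3,4-dihydro-2H-chromene
Product: 9 3-[(2S)-6-(benzyloxy)-2,8-dimethyl-3,4-dihydro-2H-chromen-2-yl]propan-1-ol, via aldehyde 8 (not isolated)
Conditions: O3, CH2Cl2/MeOH, −78 °C (to first faint blue); then NaBH4, −78 °C to rt
Reagents that add atoms: ozone, O=[O+][O-]
Why: Ozonolysis with reductive work-up cleaves the electron-rich trisubstituted alkene much faster than the aryl ether ring and leaves exactly the three carbons C1'–C3' on C2 as a primary alcohol.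

Step 6
Reactants: 9 3-[(2S)-6-(benzyloxy)-2,8-dimethyl-3,4-dihydro-2H-chromen-2-yl]propan-1-ol
Product: 10 (2S)-6-(benzyloxy)-2-(3-bromopropyl)-2,8-dimethyl-3,4-dihydro-2H-chromene
Conditions: CBr4 (1.3 equiv), PPh3 (1.3 equiv), CH2Cl2, 0 °C
Reagents that add atoms: carbon tetrabromide, BrC(Br)(Br)Br
Why: The Appel reaction turns the primary alcohol into the bromide under neutral conditions that leave both ethers intact.

Step 7
Reactants: 11 (R)-(−)-citronellyl bromide; 12 (S)-(−)-propylene oxide (1.2 equiv)
Product: 14 (2S,6S)-6,10-dimethylundec-9-en-2-ol, via citronellylmagnesium bromide 13 (not isolated)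
Conditions: Mg, THF, 40 °C; then CuI (10 mol%), 12, THF, −30 to 0 °C; aqueous work-up
Reagents that add atoms: none
Why: Copper-catalysed SN2 opening of the epoxide by the primary Grignard reagent at the unsubstituted CH2 keeps the C–O stereocentre of (S)-propylene oxide, so the (2S)-carbinol is obtained next to the unchanged citronellyl stereocentre.

Step 8
Reactants: 14 (2S,6S)-6,10-dimethylundec-9-en-2-ol
Product: 15 (2S,6S)-6,10-dimethylundec-9-en-2-yl 4-methylbenzenesulfonate
Conditions: TsCl (1.3 equiv), Et3N (2 equiv), DMAP (cat.), CH2Cl2, 0 °C to rt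
Reagents that add atoms: 4-toluenesulfonyl chloride, Cc1ccc(cc1)S(Cl)(=O)=O
Why: O-Sulfonylation (tosylation) activates the carbinol with retention because only the O–H bond is replaced.

Step 9
Reactants: 10 (2S)-6-(benzyloxy)-2-(3-bromopropyl)-2,8-dimethyl-3,4-dihydro-2H-chromene (1.3 equiv); 15 (2S,6S)-6,10-dimethylundec-9-en-2-yl 4-methylbenzenesulfonate
Product: 17 (2R)-6-(benzyloxy)-2,8-dimethyl-2-[(4R,8S)-4,8,12-trimethyltridec-11-en-1-yl]-3,4-dihydro-2H-chromene, via chromanylpropylmagnesium bromide 16 (not isolated)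
Conditions: 10, Mg, THF, 40 °C; then 15, CuI (10 mol%), TMEDA (20 mol%), LiOMe (1.0 equiv, additive), THF, 0 °C
Reagents that add atoms: none
Why: Magnesium insertion gives the primary Grignard reagent 16, which transmetalates to a TMEDA/methoxide-ligated alkylcuprate of monovalent copper; this attacks C4' of tosylate 15 from the face opposite the leaving group (SN2-type oxidative addition to trivalent copper) and reductive elimination forms the C3'–C4' bond. The closest known reaction type is the copper-catalysed cross-coupling of non-activated secondary alkyl tosylates with alkyl Grignard reagents, which is stereospecific with inversion, together with the classical displacement of secondary tosylates by organocuprates. No ring is closed. The new C4' stereocentre is controlled solely by the (2S) carbinol configuration of 15 (from (S)-propylene oxide), which is inverted to give (4'R); the C2 and C8' centres lie far from the reacting atoms and are not touched. The step needs substitution to win over E2 elimination and over single-electron pathways that would scramble C4'; the sulfonate leaving group (no halide to be abstracted), the unhindered methyl-flanked secondary carbon, the primary nucleophile and the low temperature should secure this.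

Step 10
Reactants: 17 (2R)-6-(benzyloxy)-2,8-dimethyl-2-[(4R,8S)-4,8,12-trimethyltridec-11-en-1-yl]-3,4-dihydro-2H-chromene
Product: 18 δ-tocopherol, (2R)-2,8-dimethyl-2-[(4R,8R)-4,8,12-trimethyltridecyl]-3,4-dihydro-2H-chromen-6-ol
Conditions: H2 (3 bar), 10% Pd/C, EtOAc/EtOH, rt
Reagents that add atoms: none
Why: Catalytic hydrogenation over Pd/C saturates the trisubstituted alkene (no new stereocentre) and hydrogenolyses the benzyl ether in the same operation, while the non-benzylic chroman C–O bonds and the three stereocentres are left alone.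

Compound list
1 | 3-bromo-5-methylphenol | Cc1cc(O)cc(Br)c1 | starting material
2 | 1-(benzyloxy)-3-bromo-5-methylbenzene | Cc1cc(OCc2ccccc2)cc(Br)c1 | intermediate
3 | 5-(benzyloxy)-1,2-dibromo-3-methylbenzene | Cc1cc(OCc2ccccc2)cc(Br)c1Br | intermediate
4 | (R)-(−)-linalool, (3R)-3,7-dimethylocta-1,6-dien-3-ol | CC(C)=CCC[C@@](C)(O)C=C | starting material
5 | (3S)-1-(9-borabicyclo[3.3.1]nonan-9-yl)-3,7-dimethyloct-6-en-3-ol (B-alkyl-9-BBN borane, not isolated) | CC(C)=CCC[C@@](C)(O)CCB1C2CCCC1CCC2 | intermediate
6 | (3R)-1-[5-(benzyloxy)-2-bromo-3-methylphenyl]-3,7-dimethyloct-6-en-3-ol | CC(C)=CCC[C@@](C)(O)CCc1cc(OCc2ccccc2)cc(C)c1Br | intermediate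
7 | (2R)-6-(benzyloxy)-2,8-dimethyl-2-(4-methylpent-3-en-1-yl)-3,4-dihydro-2H-chromene | Cc1cc(OCc2ccccc2)cc2c1O[C@](C)(CCC=C(C)C)CC2 | intermediate
8 | 3-[(2S)-6-(benzyloxy)-2,8-dimethyl-3,4-dihydro-2H-chromen-2-yl]propanal (not isolated) | Cc1cc(OCc2ccccc2)cc2c1O[C@](C)(CCC=O)CC2 | intermediate
9 | 3-[(2S)-6-(benzyloxy)-2,8-dimethyl-3,4-dihydro-2H-chromen-2-yl]propan-1-ol | Cc1cc(OCc2ccccc2)cc2c1O[C@](C)(CCCO)CC2 | intermediate
10 | (2S)-6-(benzyloxy)-2-(3-bromopropyl)-2,8-dimethyl-3,4-dihydro-2H-chromene | Cc1cc(OCc2ccccc2)cc2c1O[C@](C)(CCCBr)CC2 | intermediate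
11 | (R)-(−)-citronellyl bromide, (6R)-8-bromo-2,6-dimethyloct-2-ene | BrCC[C@H](C)CCC=C(C)C | starting material
12 | (S)-(−)-propylene oxide, (2S)-2-methyloxirane | C[C@H]1CO1 | starting material
13 | [(3R)-3,7-dimethyloct-6-en-1-yl]magnesium bromide (not isolated) | Br[Mg]CC[C@H](C)CCC=C(C)C | intermediate
14 | (2S,6S)-6,10-dimethylundec-9-en-2-ol | C[C@H](O)CCC[C@H](C)CCC=C(C)C | intermediate
15 | (2S,6S)-6,10-dimethylundec-9-en-2-yl 4-methylbenzenesulfonate | C[C@H](OS(=O)(=O)c1ccc(C)cc1)CCC[C@H](C)CCC=C(C)C | intermediate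
16 | {3-[(2S)-6-(benzyloxy)-2,8-dimethyl-3,4-dihydro-2H-chromen-2-yl]propyl}magnesium bromide (not isolated) | Cc1cc(OCc2ccccc2)cc2c1O[C@](C)(CCC[Mg]Br)CC2 | intermediate
17 | (2R)-6-(benzyloxy)-2,8-dimethyl-2-[(4R,8S)-4,8,12-trimethyltridec-11-en-1-yl]-3,4-dihydro-2H-chromene | Cc1cc(OCc2ccccc2)cc2c1O[C@](C)(CCC[C@H](C)CCC[C@H](C)CCC=C(C)C)CC2 | intermediate
18 | δ-tocopherol, (2R)-2,8-dimethyl-2-[(4R,8R)-4,8,12-trimethyltridecyl]-3,4-dihydro-2H-chromen-6-ol | Cc1cc(O)cc2c1O[C@](C)(CCC[C@H](C)CCC[C@H](C)CCCC(C)C)CC2 | target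

Total step count: 10 steps.
Longest linear sequence: 8 steps (steps 1, 2, 3, 4, 5, 6, 9, 10, from 3-bromo-5-methylphenol).

Steps most likely to fail

Step 9 (key coupling). E2 elimination of the unactivated secondary tosylate, partial loss of stereochemical fidelity through single-electron pathways, and Wurtz-type homocoupling during Grignard formation may erode the yield or the C4' purity. The fallback sets out from 10 and comes back at 17; it replaces the unactivated electrophile by an activated one and attaches the tail afterwards. tert-Butyl (S)-lactate is treated with Tf2O and 2,6-lutidine (CH2Cl2, −78 °C) to give tert-butyl (2S)-2-{[(trifluoromethyl)sulfonyl]oxy}propanoate F1. Grignard reagent 16 (from 10 and Mg) displaces this α-triflyloxy ester under ZnCl2 catalysis (THF, 0 °C), a substitution known to run with clean inversion, to give tert-butyl (2S)-5-[(2R)-6-(benzyloxy)-2,8-dimethyl-3,4-dihydro-2H-chromen-2-yl]-2-methylpentanoate F2, which already holds the C3'–C4' bond and the correct C4' configuration. LiAlH4 (THF, 0 °C) should give (2S)-5-[(2R)-6-(benzyloxy)-2,8-dimethyl-3,4-dihydro-2H-chromen-2-yl]-2-methylpentan-1-ol F3, and TsCl/pyridine its tosylate, (2S)-5-[(2R)-6-(benzyloxy)-2,8-dimethyl-3,4-dihydro-2H-chromen-2-yl]-2-methylpentyl 4-methylbenzenesulfonate F4. Coupling of this primary tosylate with citronellylmagnesium bromide 13 (from 11) under Li2CuCl4 catalysis (THF, −20 °C to rt) forms C5'–C6' and should deliver 17.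

Step 3 (hydroboration and site-selective Suzuki–Miyaura coupling). Discrimination between the two C–Br bonds may be insufficient, leading to coupling at the flanked bromide or to twofold coupling. The fallback sets out from 2 and comes back at 6; it replaces steric discrimination by discrimination through the halogen. Aromatic Finkelstein exchange (CuI cat., trans-N,N'-dimethylcyclohexane-1,2-diamine, NaI, dioxane, 110 °C) converts 2 into 1-(benzyloxy)-3-iodo-5-methylbenzene F5. Para bromination with NBS in MeCN gives 5-(benzyloxy)-2-bromo-1-iodo-3-methylbenzene F6. B-Alkyl Suzuki–Miyaura coupling of borane 5 (from 4) with F6 (PdCl2(dppf), aq. NaOH, THF, rt to 40 °C) then takes place only at the C–I bond and should give 6.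

Step 4 (ring closure). Oxidative addition of zerovalent palladium into the di-ortho-substituted, electron-rich C–Br bond may be slow, with hydrodebromination competing. The fallback sets out from 6 and comes back at 7; it forms the ring by addition of the tertiary hydroxyl to a quinone carbonyl instead of by cross-coupling, again without breaking the C2–O bond.
- Bromine–lithium exchange and oxidation of the borate (n-BuLi 2.2 equiv, THF, −78 °C; B(OMe)3; then H2O2, NaOH) gives 4-(benzyloxy)-2-[(3R)-3-hydroxy-3,7-dimethyloct-6-en-1-yl]-6-methylphenol F7.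
- PhI(OAc)2 in MeCN/H2O (0 °C) oxidises this para-alkoxyphenol to 2-[(3R)-3-hydroxy-3,7-dimethyloct-6-en-1-yl]-6-methylcyclohexa-2,5-diene-1,4-dione F8.
- HC(OMe)3, MeOH and catalytic H2SO4 close the cyclic mixed ketal (2R)-8a-methoxy-2,8-dimethyl-2-(4-methylpent-3-en-1-yl)-3,4-dihydro-2H-chromen-6(8aH)-one F9.
- Reduction with Zn in AcOH (or ascorbic acid) expels the 8a-methoxy group with aromatisation to (2R)-2,8-dimethyl-2-(4-methylpent-3-en-1-yl)-3,4-dihydro-2H-chromen-6-ol F10.
- Benzylation (BnBr, K2CO3, DMF) returns 7.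

Further compounds
F1 | step 9 | tert-butyl (2S)-2-{[(trifluoromethyl)sulfonyl]oxy}propanoate | C[C@H](OS(=O)(=O)C(F)(F)F)C(=O)OC(C)(C)C
F2 | step 9 | tert-butyl (2S)-5-[(2R)-6-(benzyloxy)-2,8-dimethyl-3,4-dihydro-2H-chromen-2-yl]-2-methylpentanoate | Cc1cc(OCc2ccccc2)cc2c1O[C@](C)(CCC[C@H](C)C(=O)OC(C)(C)C)CC2
F3 | step 9 | (2S)-5-[(2R)-6-(benzyloxy)-2,8-dimethyl-3,4-dihydro-2H-chromen-2-yl]-2-methylpentan-1-ol | Cc1cc(OCc2ccccc2)cc2c1O[C@](C)(CCC[C@H](C)CO)CC2
F4 | step 9 | (2S)-5-[(2R)-6-(benzyloxy)-2,8-dimethyl-3,4-dihydro-2H-chromen-2-yl]-2-methylpentyl 4-methylbenzenesulfonate | Cc1cc(OCc2ccccc2)cc2c1O[C@](C)(CCC[C@H](C)COS(=O)(=O)c3ccc(C)cc3)CC2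
F5 | step 3 | 1-(benzyloxy)-3-iodo-5-methylbenzene | Cc1cc(OCc2ccccc2)cc(I)c1
F6 | step 3 | 5-(benzyloxy)-2-bromo-1-iodo-3-methylbenzene | Cc1cc(OCc2ccccc2)cc(I)c1Br
F7 | step 4 | 4-(benzyloxy)-2-[(3R)-3-hydroxy-3,7-dimethyloct-6-en-1-yl]-6-methylphenol | CC(C)=CCC[C@@](C)(O)CCc1cc(OCc2ccccc2)cc(C)c1O
F8 | step 4 | 2-[(3R)-3-hydroxy-3,7-dimethyloct-6-en-1-yl]-6-methylcyclohexa-2,5-diene-1,4-dione | CC(C)=CCC[C@@](C)(O)CCC1=CC(=O)C=C(C)C1=O
F9 | step 4 | (2R)-8a-methoxy-2,8-dimethyl-2-(4-methylpent-3-en-1-yl)-3,4-dihydro-2H-chromen-6(8aH)-one (C8a epimers) | CC1=CC(=O)C=C2CC[C@@](C)(CCC=C(C)C)OC12OC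
F10 | step 4 | (2R)-2,8-dimethyl-2-(4-methylpent-3-en-1-yl)-3,4-dihydro-2H-chromen-6-ol | Cc1cc(O)cc2c1O[C@](C)(CCC=C(C)C)CC2
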